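The route rests on cutting the C4–C5 bond of ring B. The isopropenyl group that carvone places on C2 already contains C3, its methyl and C4, and C4 lies one bond from the C5 carbonyl, so a Lewis-acid-promoted type 2 carbonyl-ene reaction closes ring B in one operation, forming C4–C5, the C5 oxygen and an exocyclic C3 methylene on a cis-fused decalin. The precursor is ring A carrying a cis C1/C10 acetonide, the C2 isopropenyl group and, cis to it on C7, a C(CHO)=C(CH3)2 arm (C5 aldehyde, C6 isopropylidene), assembled from (R)-carvone by an Ireland–Claisen relay from a C9 senecioate.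

Key step: step 11

Numbering: atoms follow the target (C1 and C10 acetoxy carbons, C2 and C7 fusion carbons, C3 methyl-bearing, C4 carbinol, C5 ketone, C6 isopropylidene-bearing, C8=C9 with methyl on C9); ring A is C1, C2, C7–C10 and ring B is C2–C7.

Remark: enolate hydroxylation next to C2 is assumed to occur anti to the isopropenyl group, so C1 is corrected by inversion at the outset; the aldehyde is cyclised as its conjugated C6-isopropylidene isomer 22 (isomer 21 with a C6 isopropenyl group is its in-flask precursor), so that C6 is no stereocentre and the C3 methylene is the only 1,1-disubstituted alkene left for the later reduction.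

Step 1
Reactants: 1 (R)-(−)-carvone
Product: 3 trans-6-hydroxycarvone, via potassium dienolate 2 (not isolated)
Conditions: KN(SiMe3)2 (KHMDS), THF, −78 °C; then 2-(phenylsulfonyl)-3-phenyloxaziridine, −78 °C; aq. NH4Cl
Reagents that add atoms: 2-(phenylsulfonyl)-3-phenyloxaziridine, O=S(=O)(N1OC1c1ccccc1)c1ccccc1
Why: Kinetic deprotonation at the only α′ position (C1) and N-sulfonyloxaziridine enolate hydroxylation are standard, and the oxidant should approach the dienolate anti to the pseudo-axial C2 isopropenyl group, which sets the C1 carbinol trans to it.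

Step 2
Reactants: 3 trans-6-hydroxycarvone; 4 4-nitrobenzoic acid
Product: 5 cis-6-(4-nitrobenzoyloxy)carvone
Conditions: PPh3, DIAD, THF, 0 → 23 °C
Reagents that add atoms: 4-nitrobenzoic acid (4), OC(=O)c1ccc(cc1)[N+](=O)[O-]
Why: Mitsunobu esterification displaces the oxyphosphonium ion by SN2 with inversion (the same situation as a trans-2-alkylcyclohexanol), which places the C1 oxygen cis to the C2 isopropenyl group.

Step 3
Reactants: 5 cis-6-(4-nitrobenzoyloxy)carvone
Product: 7 all-cis diol, via hydroxy ester 6 (not isolated)
Conditions: NaBH4, CeCl3·7H2O, MeOH, −78 → 0 °C; then K2CO3 (cat.), 23 °C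
Reagents that add atoms: none
Why: Luche 1,2-reduction delivers hydride to C10 from the face opposite the C1 acyloxy and C2 isopropenyl groups, setting the C10 carbinol cis to both, and methanolysis of the activated ester follows only after C1 has ceased to be α to a ketone and can no longer epimerise.

Step 4
Reactants: 7 all-cis diol
Product: 8 epoxy diol
Conditions: VO(acac)2 (cat.), t-BuOOH, CH2Cl2, 0 → 23 °C
Reagents that add atoms: tert-butyl hydroperoxide, CC(C)(C)OO
Why: Vanadium-catalysed hydroxyl-directed epoxidation of the cyclic allylic alcohol places the C8–C9 epoxide syn to the C10 hydroxyl and leaves the isopropenyl group untouched.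

Step 5
Reactants: 8 epoxy diol; 9 2,2-dimethoxypropane
Product: 10 epoxy acetonide
Conditions: PPTS (cat.), CH2Cl2, 0 → 23 °C
Reagents that add atoms: 2,2-dimethoxypropane (9), COC(C)(C)OC
Why: Acid-catalysed transketalisation closes the five-membered acetonide on the cis C1/C10 diol, and pyridinium tosylate is mild enough to spare the trisubstituted epoxide.

Step 6
Reactants: 10 epoxy acetonide
Product: 13 tertiary allylic alcohol, via phenylselenide 11 (not isolated), via selenoxide 12 (not isolated)
Conditions: (PhSe)2, NaBH4, EtOH, 23 → 78 °C; then THF, 30% H2O2, 0 → 23 °C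
Reagents that add atoms: none
Why: Selenide opening of the epoxide by SN2 attack at the secondary C8 followed by selenoxide syn elimination toward C7 (C9 bears no hydrogen) is the standard epoxide-to-allylic-alcohol transposition and leaves the C9 oxygen on the acetonide face.

Step 7
Reactants: 13 tertiary allylic alcohol; 14 3-methylbut-2-enoyl chloride
Product: 16 C9 senecioate, via lithium alkoxide 15 (not isolated)
Conditions: n-BuLi, THF, −78 °C; then 14, −78 → 0 °C
Reagents that add atoms: 3-methylbut-2-enoyl chloride (14), CC(C)=CC(Cl)=O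
Why: O-acylation of the preformed lithium alkoxide is the reliable esterification of a hindered tertiary alcohol and touches no stereocentre.

Step 8
Reactants: 16 C9 senecioate
Product: 19 isopropenyl acid, via silyl ketene acetal 17 (not isolated), via silyl ester 18 (not isolated)
Conditions: LiN(i-Pr)2 (LDA), Me3SiCl, Et3N, THF, −78 → 60 °C; then aq. citric acid, 0 °C
Reagents that add atoms: none
Why: Ireland–Claisen rearrangement of the γ-deprotonated, O-silylated senecioate transfers its α-carbon suprafacially from the C9 oxygen to C7, which fixes the C6–C7 bond cis to the C2 isopropenyl group, forms C8=C9 and gives the α-isopropenyl acid typical of tertiary-allyl 3-methylbut-2-enoates (the C6 epimers are inconsequential).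

Step 9
Reactants: 19 isopropenyl acid
Product: 20 primary alcohol
Conditions: LiAlH4, THF, 0 → 23 °C
Reagents that add atoms: none
Why: Hydride reduction of the carboxylic acid to the C5 primary alcohol is routine, and the acetonide and alkenes are inert.

Step 10
Reactants: 20 primary alcohol
Product: 22 isopropylidene enal, via isopropenyl aldehyde 21 (not isolated)
Conditions: Dess–Martin periodinane, NaHCO3, CH2Cl2, 0 °C; then DBU (cat.), CH2Cl2, 23 °C
Reagents that add atoms: none
Why: Dess–Martin oxidation gives the β,γ-unsaturated aldehyde, and base-mediated enolisation with γ-protonation moves the C6 isopropenyl double bond into conjugation, which erases the C6 stereocentre while C7, not acidified by the carbonyl, keeps its configuration.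

Step 11
Reactants: 22 isopropylidene enal
Product: 23 cis-decalin allylic alcohol
Conditions: Me2AlCl (2.5 equiv), CH2Cl2, −78 → −20 °C; aq. potassium sodium tartrate
Reagents that add atoms: none
Why: Me2AlCl activates the aldehyde of 22, the terminal carbon C4 of the C2 isopropenyl group adds to C5 while a hydrogen of the isopropenyl methyl passes to oxygen through a six-membered ene array, and the resulting alcohol–aluminium complex loses methane, so no protic acid is left to move the new double bond. The closest known reaction type is the Me2AlCl-promoted type 2 intramolecular carbonyl-ene cyclisation of aldehydes onto 1,1-disubstituted alkenes, which gives 3-methylenecyclohexanols, together with the ene closure of conjugated aldehydes of the citral type. Ring B closes as a six-membered ring with the ene unit tethered through its central carbon C3 and bonding through C4 to the carbonyl carbon (exo with respect to C=O) in a chair-like array. The only new stereocentre, C5, is set by that chair, in which oxygen points toward the transferring hydrogen, but its configuration is irrelevant because C5 is later oxidised; the cis fusion is inherited from the cis C2 and C7 substituents. The step needs site selectivity and an exocyclic alkene: only the C2 isopropenyl group reaches C5 in a six-membered array, whereas C8=C9 could only close a four- or five-membered ring, and allylic 1,3-strain with the C6 isopropylidene group keeps H7 in the enal plane and so holds C2 gauche to C5.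

Step 12
Reactants: 23 cis-decalin allylic alcohol
Product: 24 C3-methyl allylic alcohol
Conditions: Mn(dpm)3 (cat.; dpm = 2,2,6,6-tetramethylheptane-3,5-dionate), PhSiH3, t-BuOOH, i-PrOH, 23 °C
Reagents that add atoms: none
Why: Manganese-hydride hydrogen-atom-transfer hydrogenation reduces the 1,1-disubstituted C3 methylene faster than the tri- and tetrasubstituted alkenes, and hydrogen delivery to the tertiary C3 radical should give the more stable equatorial methyl (cis to H2 and H7), because allylic 1,3-strain from the isopropylidene group holds C7–C8 axial on ring B so that the epimeric methyl would be syn-axial to C8.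

Step 13
Reactants: 24 C3-methyl allylic alcohol
Product: 25 isopropylidene enone
Conditions: Dess–Martin periodinane, NaHCO3, CH2Cl2, 0 → 23 °C
Reagents that add atoms: none
Why: Dess–Martin oxidation of the allylic C5 carbinol gives the conjugated isopropylidene ketone, and both C5 epimers converge.

Step 14
Reactants: 25 isopropylidene enone
Product: 26 enone diol
Conditions: AcOH/H2O (4:1), 45 °C
Reagents that add atoms: none
Why: Aqueous-acid hydrolysis of the acetonide is routine, and the enone and the C8=C9 alkene tolerate dilute acetic acid.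

Step 15
Reactants: 26 enone diol; 27 acetic anhydride
Product: 28 enone diacetate
Conditions: pyridine, DMAP (cat.), CH2Cl2, 0 → 23 °C
Reagents that add atoms: acetic anhydride (27), CC(=O)OC(C)=O
Why: DMAP-catalysed acetylation of both secondary alcohols is done before C4 is oxygenated, so no selective acylation of a triol is ever needed.

Step 16
Reactants: 28 enone diacetate
Product: 30 C4-epimeric ketol, via potassium enolate 29 (not isolated)
Conditions: KN(SiMe3)2 (KHMDS, 1.05 equiv), THF, −78 °C; then 2-(phenylsulfonyl)-3-phenyloxaziridine, −78 °C; AcOH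
Reagents that add atoms: 2-(phenylsulfonyl)-3-phenyloxaziridine, O=S(=O)(N1OC1c1ccccc1)c1ccccc1
Why: Kinetic α′-deprotonation at C4 of the isopropylidene enone (faster at −78 °C than γ-deprotonation or acetate enolisation) and N-sulfonyloxaziridine hydroxylation should deliver oxygen axially from the convex face, giving mainly the C4 epimer with hydroxyl cis to the C3 methyl.

Step 17
Reactants: 30 C4-epimeric ketol
Product: 31 target CNP0333818.1
Conditions: DBU (cat.), CH2Cl2, 23 °C
Reagents that add atoms: none
Why: Base-catalysed epimerisation of the α-ketol through its enediol leads to the target configuration, because protonation at C4 from the convex face and the preference for an equatorial, hydrogen-bonded hydroxyl trans to the C3 methyl point the same way.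

Compound list
1 | (R)-(−)-carvone | CC1=CC[C@H](CC1=O)C(C)=C | starting material
2 | potassium dienolate of 1 (enolate oxygen on C10, C1=C10 and C8=C9 double bonds) | [K+].[O-]C1=C[C@H](C(C)=C)CC=C1C | intermediate
3 | trans-6-hydroxycarvone, (5S,6S)-6-hydroxy-2-methyl-5-(prop-1-en-2-yl)cyclohex-2-en-1-one (C1 hydroxyl trans to the C2 isopropenyl group) | O[C@H]1[C@H](C(C)=C)CC=C(C)C1=O | intermediate
4 | 4-nitrobenzoic acid | OC(=O)c1ccc(cc1)[N+](=O)[O-] | starting material
5 | cis-6-(4-nitrobenzoyloxy)carvone (C1 ester oxygen cis to the C2 isopropenyl group) | O=C(O[C@@H]1[C@H](C(C)=C)CC=C(C)C1=O)c1ccc(cc1)[N+](=O)[O-] | intermediate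
6 | hydroxy ester: C10 carbinol and C1 4-nitrobenzoate, both cis to the C2 isopropenyl group | O=C(O[C@@H]1[C@H](C(C)=C)CC=C(C)[C@@H]1O)c1ccc(cc1)[N+](=O)[O-] | intermediate
7 | all-cis diol: 3-methyl-6-(prop-1-en-2-yl)cyclohex-3-ene-1,2-diol with both hydroxyls (C1, C10) cis to the isopropenyl group | O[C@@H]1[C@H](C(C)=C)CC=C(C)[C@@H]1O | intermediate
8 | epoxy diol: 7 with a C8–C9 epoxide on the face of the hydroxyls | O[C@@H]1[C@H](C(C)=C)C[C@@H]2O[C@]2(C)[C@@H]1O | intermediate
9 | 2,2-dimethoxypropane | COC(C)(C)OC | starting material
10 | epoxy acetonide: C1/C10 acetonide of 8 | CC1(C)O[C@@H]2[C@H](C(C)=C)C[C@@H]3O[C@]3(C)[C@@H]2O1 | intermediate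
11 | phenylselenide: C8 SePh trans to the C9 tertiary hydroxyl, which stays on the acetonide face | CC1(C)O[C@@H]2[C@H](C(C)=C)C[C@@H]([Se]c3ccccc3)[C@](C)(O)[C@@H]2O1 | intermediate
12 | selenoxide of 11 | CC1(C)O[C@@H]2[C@H](C(C)=C)C[C@@H]([Se](=O)c3ccccc3)[C@](C)(O)[C@@H]2O1 | intermediate
13 | tertiary allylic alcohol: C9 hydroxyl (cis to acetonide and isopropenyl), C9 methyl, C7=C8 alkene | CC1(C)O[C@@H]2[C@H](C(C)=C)C=C[C@](C)(O)[C@@H]2O1 | intermediate
14 | 3-methylbut-2-enoyl chloride | CC(C)=CC(Cl)=O | starting material
15 | lithium alkoxide of 13 | [Li+].CC1(C)O[C@@H]2[C@H](C(C)=C)C=C[C@](C)([O-])[C@@H]2O1 | intermediate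
16 | C9 senecioate (3-methylbut-2-enoate) of 13 | CC1(C)O[C@@H]2[C@H](C(C)=C)C=C[C@](C)(OC(=O)C=C(C)C)[C@@H]2O1 | intermediate
17 | trimethylsilyl dienyl ketene acetal of 16 | CC1(C)O[C@@H]2[C@H](C(C)=C)C=C[C@](C)(OC(O[Si](C)(C)C)=CC(C)=C)[C@@H]2O1 | intermediate
18 | trimethylsilyl ester of 19 | CC1(C)O[C@@H]2[C@H](C(C)=C)[C@H](C(C(=O)O[Si](C)(C)C)C(C)=C)C=C(C)[C@@H]2O1 | intermediate
19 | isopropenyl acid: ring A with C1/C10 acetonide, C2 isopropenyl, C8=C9 and cis C7 CH(isopropenyl)CO2H arm (C6 epimers) | CC1(C)O[C@@H]2[C@H](C(C)=C)[C@H](C(C(O)=O)C(C)=C)C=C(C)[C@@H]2O1 | intermediate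
20 | primary alcohol: C5 CH2OH analogue of 19 (C6 epimers) | CC1(C)O[C@@H]2[C@H](C(C)=C)[C@H](C(CO)C(C)=C)C=C(C)[C@@H]2O1 | intermediate
21 | isopropenyl aldehyde: C7 CH(isopropenyl)CHO arm (C6 epimers) | CC1(C)O[C@@H]2[C@H](C(C)=C)[C@H](C(C=O)C(C)=C)C=C(C)[C@@H]2O1 | intermediate
22 | isopropylidene enal: C7 C(CHO)=C(CH3)2 arm cis to the C2 isopropenyl group, C1/C10 acetonide | CC1(C)O[C@@H]2[C@H](C(C)=C)[C@H](C(C=O)=C(C)C)C=C(C)[C@@H]2O1 | intermediate
23 | cis-decalin allylic alcohol: C5 hydroxyl (C5 epimers), C3 exocyclic methylene, C6 isopropylidene, C1/C10 acetonide | CC1(C)O[C@@H]2[C@@H]3C(=C)CC(O)C(=C(C)C)[C@@H]3C=C(C)[C@@H]2O1 | intermediate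
24 | C3-methyl allylic alcohol: 23 with C3 methyl cis to H2 and H7 (C5 epimers) | CC1(C)O[C@@H]2[C@@H]3[C@@H](C)CC(O)C(=C(C)C)[C@@H]3C=C(C)[C@@H]2O1 | intermediate
25 | isopropylidene enone: C5 ketone of 24 | CC1(C)O[C@@H]2[C@@H]3[C@@H](C)CC(=O)C(=C(C)C)[C@@H]3C=C(C)[C@@H]2O1 | intermediate
26 | enone diol: 25 without the acetonide | O[C@@H]1[C@@H]2[C@@H](C)CC(=O)C(=C(C)C)[C@@H]2C=C(C)[C@@H]1O | intermediate
27 | acetic anhydride | CC(=O)OC(C)=O | starting material
28 | enone diacetate (4-deoxy target) | CC(=O)O[C@@H]1[C@@H]2[C@@H](C)CC(=O)C(=C(C)C)[C@@H]2C=C(C)[C@@H]1OC(C)=O | intermediate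
29 | potassium enolate of 28 (C4=C5) | [K+].CC(=O)O[C@@H]1[C@@H]2[C@@H](C)C=C([O-])C(=C(C)C)[C@@H]2C=C(C)[C@@H]1OC(C)=O | intermediate
30 | C4-epimeric ketol: C4 hydroxyl axial, cis to the C3 methyl | CC(=O)O[C@@H]1[C@@H]2[C@@H](C)[C@@H](O)C(=O)C(=C(C)C)[C@@H]2C=C(C)[C@@H]1OC(C)=O | intermediate
31 | target CNP0333818.1 | CC(=O)O[C@@H]1[C@@H]2[C@@H](C)[C@H](O)C(=O)C(=C(C)C)[C@@H]2C=C(C)[C@@H]1OC(C)=O | target

Total step count: 17. Longest linear sequence: 17 steps (1 to 31).

Steps most likely to fail

Step 11 (key step). The conjugated aldehyde is a weaker enophile than a saturated one, so methyl transfer from aluminium to C5 or ionisation of the allylic aluminium alkoxide may overtake ring closure. The fallback closes the ring on the non-conjugated aldehyde and brings both double bonds into conjugation afterwards. It sets out from 21, taken on without the DBU treatment. Me2AlCl in CH2Cl2 at −78 °C should give the isopropenyl homoallylic alcohol F1. Dess–Martin oxidation then gives the doubly β,γ-unsaturated ketone F2, and DBU moves both alkenes into conjugation to give the cross-conjugated dienone F3. Li (2.2 equiv) in NH3/THF with t-BuOH (1 equiv) at −78 °C, then NH4Cl, should reduce only the less substituted C3=C4 enone, because the dienolate formed resists further reduction, and protonation at C3 should give the equatorial methyl. The fallback returns to the route at 25.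

Step 12. Hydrogen-atom delivery to the C3 radical may show poor facial selectivity, or hydrogen-atom transfer to C8=C9 may compete. The fallback sets C3 by hydroxyl-directed hydrogenation and sets out from 23. Dess–Martin oxidation with NaHCO3 buffer gives the methylene enone F4. NaBH4 with CeCl3·7H2O in MeOH at −78 °C adds hydride from the convex face and should give the concave-face C5 carbinol F5. [Rh(nbd)(dppb)]BF4 under H2 (50 bar) in CH2Cl2 then delivers hydrogen to C3 from the face of that homoallylic hydroxyl, which places the methyl on the convex face. The product is 24 as a single C5 epimer, where the route resumes.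

Step 2. The activated ketol may eliminate toward an aromatic phenol, or inversion at the hindered carbinol may be incomplete. The fallback sets C1 by hydride delivery instead of substitution and sets out from 3. TBSCl and imidazole in DMF give the silyl ether F6. NaBH4 with CeCl3·7H2O in MeOH at −78 °C gives the C10 carbinol F7 with hydroxyl cis to the isopropenyl group. Ac2O, pyridine and DMAP give the C10 acetate F8, and HF·pyridine in THF frees the C1 hydroxyl to give the hydroxy acetate F9. Dess–Martin oxidation gives the C1 ketone F10. LiAlH4 in THF at −78 → 0 °C reduces the ketone from the face opposite the C2 isopropenyl and C10 acetoxy groups and cleaves the acetate. The fallback returns to the route at 7.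

Further compounds
F1 | step 11 | cis-fused decalin with C5 hydroxyl, C3 exocyclic methylene, C6 isopropenyl and C1/C10 acetonide (C5, C6 epimers) | CC1(C)O[C@@H]2[C@@H]3C(=C)CC(O)C(C(C)=C)[C@@H]3C=C(C)[C@@H]2O1
F2 | step 11 | C5 ketone of F1 (C6 epimers) | CC1(C)O[C@@H]2[C@@H]3C(=C)CC(=O)C(C(C)=C)[C@@H]3C=C(C)[C@@H]2O1
F3 | step 11 | cross-conjugated dienone: C3=C4 with methyl on C3, C5 ketone, C6 isopropylidene | CC1(C)O[C@@H]2[C@@H]3C(C)=CC(=O)C(=C(C)C)[C@@H]3C=C(C)[C@@H]2O1
F4 | step 12 | methylene enone: C5 ketone of 23 | CC1(C)O[C@@H]2[C@@H]3C(=C)CC(=O)C(=C(C)C)[C@@H]3C=C(C)[C@@H]2O1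
F5 | step 12 | C5 carbinol of F4 with hydroxyl on the concave face | CC1(C)O[C@@H]2[C@@H]3C(=C)C[C@H](O)C(=C(C)C)[C@@H]3C=C(C)[C@@H]2O1
F6 | step 2 | tert-butyldimethylsilyl ether of 3 | CC(C)(C)[Si](C)(C)O[C@H]1[C@H](C(C)=C)CC=C(C)C1=O
F7 | step 2 | C10 carbinol of F6 (hydroxyl cis to the isopropenyl group) | CC(C)(C)[Si](C)(C)O[C@H]1[C@H](C(C)=C)CC=C(C)[C@@H]1O
F8 | step 2 | C10 acetate of F7 | CC(C)(C)[Si](C)(C)O[C@H]1[C@H](C(C)=C)CC=C(C)[C@@H]1OC(C)=O
F9 | step 2 | hydroxy acetate: C1 hydroxyl trans to the isopropenyl group, C10 acetate | O[C@H]1[C@H](C(C)=C)CC=C(C)[C@@H]1OC(C)=O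
F10 | step 2 | C1 ketone of F9 | O=C1[C@H](C(C)=C)CC=C(C)[C@@H]1OC(C)=O
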